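**Retrosynthetic overview**

1. Both C2–aryl bonds of the two trans-2,3-diaryl-2,3-dihydrobenzofurans are cut last (nickel decarboxylative arylation), so each heterocycle is traced to a 3-aryl-2,3-dihydrobenzofuran-2-carboxylic acid.
2. Each acid is the ring-contraction product of a six-membered 4-aryl-3,4-dihydrocoumarin: α-bromination, hydroxide opening of the lactone and O-alkylation by the freed phenoxide. The lactone carbonyl is a temporary ring atom and activating group that ends as the traceless CO2H.
3. Enabling feature of the inner ring: O1 sits on aromatic C7a ortho to C3a, C3a carries C3 with its resorcinol ring, and only C2 separates C3 from O1. One carbonyl carbon inserted between O1 and C2 therefore gives the coumarin ring O1–C(=O)–C2–C3–C3a–C7a; the second oxygen of that benzene ring (C4) is an ether, so only O1 can close, and C2 needs an aryl group exactly where the extruded carbon is left.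
4. Stereocontrol: C3 of each ring by Rh/(S)-SEGPHOS 1,4-addition of the 3,5-dioxygenated arylboronic acid to the coumarin; C2 by trans-selective capture of the C2 radical.
5. Ring order: coumarin A (from resveratrol) → outer dihydrobenzofuran → coumarin B attached through its C8 → inner dihydrobenzofuran (key contraction) → 2,4-dioxygenated aryl ring → deprotection.

Key step: step 14

Abbreviations: MOM = CH2OCH3, MOMO = methoxymethoxy; ring A and ring B are the benzene rings of the outer (styryl-bearing) and inner dihydrobenzofuran.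

Assumption: (S)-SEGPHOS is taken to give the (4S)-4-aryl-dihydrocoumarins, because the (R)-ligand gives (R)-4-arylchroman-2-ones in the parent series and the CIP ranking at C4 is the same here; if the sense proved opposite, the (R)-ligand would be used.

**Route**

Step 1
Reactants: 1 resveratrol
Product: 2 tri-MOM resveratrol
Conditions: NaH (3.6 equiv), MOMCl (3.6 equiv), DMF, 0 → 20 °C
Reagents that add atoms: chloromethyl methyl ether, COCCl
Why: Williamson etherification of the three phenoxides gives MOM ethers that survive all later basic, organometallic and rhodium steps and serve as directing groups in step 2.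

Step 2
Reactants: 2 tri-MOM resveratrol
Product: 4 2,6-bis(MOMO)-4-styryl benzaldehyde, via aryllithium 3 (not isolated)
Conditions: n-BuLi (1.15 equiv), THF, −20 °C, 1 h; DMF, −20 → 20 °C; H2O
Reagents that add atoms: N,N-dimethylformamide, CN(C)C=O
Why: Directed ortho-metalation: the aryl C–H flanked by two MOM ethers is the most acidic site (two cooperating directing groups), deprotonation at −20 °C should be faster than carbolithiation of the stilbene, and the aryllithium is formylated by DMF.

Step 3
Reactants: 4 2,6-bis(MOMO)-4-styryl benzaldehyde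
Product: 5 2-hydroxy-6-(MOMO)-4-styryl benzaldehyde
Conditions: HCl (0.3 M in MeOH, 1 equiv), THF, 0 → 20 °C, stopped at mono-cleavage
Reagents that add atoms: none
Why: Acid-catalysed transacetalisation: a MOM ether ortho to the formyl group is cleaved fastest, the freed phenol then forms a hydrogen bond to the carbonyl that slows loss of the second one, and the two ortho groups are equivalent, so a single mono-phenol should result.

Step 4
Reactants: 5 2-hydroxy-6-(MOMO)-4-styryl benzaldehyde
Product: 7 coumarin A, via cinnamate ester 6 (not isolated)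
Conditions: Ph3P=CHCO2Et (1.3 equiv), N,N-diethylaniline, 210 °C
Reagents that add atoms: ethyl (triphenylphosphoranylidene)acetate, CCOC(=O)C=P(c1ccccc1)(c1ccccc1)c1ccccc1
Why: Wittig olefination followed by thermal E/Z isomerisation and lactonisation (the salicylaldehyde route to coumarins); only the free phenol can lactonise, so one coumarin is formed.

Step 5
Reactants: 8 5-bromoresorcinol
Product: 9 1-bromo-3,5-bis(MOMO)benzene
Conditions: NaH (2.4 equiv), MOMCl (2.4 equiv), DMF, 0 → 20 °C
Reagents that add atoms: chloromethyl methyl ether, COCCl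
Why: Williamson etherification of both phenoxides.

Step 6
Reactants: 9 1-bromo-3,5-bis(MOMO)benzene
Product: 11 [3,5-bis(MOMO)phenyl]boronic acid, via aryllithium 10 (not isolated)
Conditions: n-BuLi (1.05 equiv), THF, −78 °C; B(OiPr)3, −78 → 20 °C; 1 M HCl to pH 5, 0 °C
Reagents that add atoms: triisopropyl borate, CC(C)OB(OC(C)C)OC(C)C; water, O
Why: Bromine–lithium exchange at −78 °C, trapping with the borate and mild hydrolysis give the boronic acid, and the MOM ethers tolerate the brief pH 5 work-up.

Step 7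
Reactants: 7 coumarin A; 11 [3,5-bis(MOMO)phenyl]boronic acid (5 equiv)
Product: 12 lactone A [(4S)-4-aryl-3,4-dihydrocoumarin]
Conditions: Rh(acac)(C2H4)2 (5 mol %), (S)-SEGPHOS (5.5 mol %), 1,4-dioxane/H2O 10:1, 60 °C
Reagents that add atoms: none
Why: Hayashi–Miyaura rhodium-catalysed asymmetric 1,4-addition: the aryl–rhodium species adds to C4 of the coumarin on the face selected by (S)-SEGPHOS, setting the 4S centre (the later C3 of the outer dihydrobenzofuran), and water protonates the rhodium enolate.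

Step 8
Reactants: 12 lactone A
Product: 16 acid A [(2S,3S)-3-aryl-2,3-dihydrobenzofuran-2-carboxylic acid], via lithium enolate 13 (not isolated), via trans-bromolactone 14 (not isolated), via ring-opened bromo acid 15 (not isolated)
Conditions: LiN(SiMe3)2 (1.1 equiv), THF, −78 °C; NBS (1.0 equiv), −78 °C; 2 M aq NaOH (5 equiv), −78 → 20 °C; 1 M HCl to pH 4, 0 °C
Reagents that add atoms: sodium hydroxide, [Na+].[OH-]
Why: Enolate bromination anti to the C4 aryl group, hydroxide cleavage of the aryl lactone and 5-exo-tet displacement of bromide by the freed phenoxide (the 3,4-dihydro form of the Perkin coumarin–benzofuran ring contraction) contract the lactone to the dihydrobenzofuran: C3 is untouched (3S), C2 is formed with inversion as the trans acid (2S) and is re-set in step 12.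

Step 9
Reactants: 17 2,6-dihydroxybenzaldehyde
Product: 19 5-hydroxycoumarin, via cinnamate ester 18 (not isolated)
Conditions: Ph3P=CHCO2Et (1.3 equiv), N,N-diethylaniline, 210 °C
Reagents that add atoms: ethyl (triphenylphosphoranylidene)acetate, CCOC(=O)C=P(c1ccccc1)(c1ccccc1)c1ccccc1
Why: Wittig olefination, thermal isomerisation and lactonisation onto either of the two equivalent phenols give the coumarin and leave the other phenol free.

Step 10
Reactants: 19 5-hydroxycoumarin
Product: 20 5-hydroxy-8-iodocoumarin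
Conditions: NIS (1.0 equiv), TsOH·H2O (10 mol %), MeCN, 0 → 20 °C
Reagents that add atoms: N-iodosuccinimide, O=C1CCC(=O)N1I
Why: Electrophilic aromatic iodination of the phenol: C8 is para to the hydroxyl group and should be attacked in preference to the ortho position C6 by the bulky iodinating agent, while the electron-poor pyranone double bond is inert.

Step 11
Reactants: 20 5-hydroxy-8-iodocoumarin
Product: 21 8-iodo-5-(MOMO)coumarin
Conditions: NaH (1.2 equiv), MOMCl (1.2 equiv), DMF, 0 °C
Reagents that add atoms: chloromethyl methyl ether, COCCl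
Why: Williamson etherification of the phenoxide; the coumarin has no other acidic site.

Step 12
Reactants: 16 acid A; 21 8-iodo-5-(MOMO)coumarin (2.5 equiv)
Product: 24 outer dihydrobenzofuran bearing coumarin B at C2, via redox-active ester 22 (not isolated), via arylzinc iodide 23 (not isolated)
Conditions: (a) 21, Zn dust, LiCl, THF, 40 °C; (b) 16, N-hydroxyphthalimide, iPrN=C=NiPr, DMAP (cat.), CH2Cl2, 20 °C; (c) solutions from (a) and (b), NiCl2·DME (20 mol %; DME = MeOCH2CH2OMe), 4,4'-di-tert-butyl-2,2'-bipyridine (40 mol %), THF/DMF, 20 °C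
Reagents that add atoms: none
Why: Nickel-catalysed decarboxylative Negishi coupling of a redox-active N-(acyloxy)phthalimide: electron transfer releases CO2 and the C2 α-alkoxy radical, which the aryl–nickel species captures on the face away from the C3 aryl group to set the 2,3-trans (2S) centre, and LiCl-promoted zinc insertion into the aryl iodide tolerates the lactone.

Step 13
Reactants: 24 outer dihydrobenzofuran bearing coumarin B; 11 [3,5-bis(MOMO)phenyl]boronic acid (8 equiv)
Product: 25 lactone B [(4S)-4-aryl-3,4-dihydrocoumarin on ring B]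
Conditions: Rh(acac)(C2H4)2 (5 mol %), (S)-SEGPHOS (5.5 mol %), 1,4-dioxane/H2O 10:1, 70 °C
Reagents that add atoms: none
Why: Hayashi–Miyaura asymmetric 1,4-addition as in step 7: catalyst control by (S)-SEGPHOS sets the 4S centre of the new lactone irrespective of the remote stereocentres, and the stilbene, which is not an acceptor, is left alone.

Step 14
Reactants: 25 lactone B
Product: 29 acid B [inner (2S,3S)-3-aryl-2,3-dihydrobenzofuran-2-carboxylic acid], via lithium enolate 26 (not isolated), via trans-bromolactone 27 (not isolated), via ring-opened bromo acid 28 (not isolated)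
Conditions: LiN(SiMe3)2 (1.1 equiv), THF, −78 °C; NBS (1.0 equiv), −78 °C; 2 M aq NaOH (5 equiv), −78 → 20 °C; 1 M HCl to pH 4, 0 °C
Reagents that add atoms: sodium hydroxide, [Na+].[OH-]
Why: LiN(SiMe3)2 deprotonates only the lactone α-CH2 to give enolate 26, NBS brominates it on the face anti to the C4 aryl group (trans-bromolactone 27), hydroxide then cleaves the aryl ester at the acyl carbon and the C7a phenoxide of 28 displaces bromide at the α-carbon. The closest known reaction type is the Perkin coumarin-to-benzofuran ring contraction, here in its 3,4-dihydro form, that is hydrolysis of an α-halo dihydrocoumarin followed by intramolecular Williamson etherification. The five-membered ring (O1, C2, C3, C3a, C7a) closes in the 5-exo-tet mode while the six-membered lactone ring made of the same five atoms plus the carbonyl carbon is opened, so the ring contracts by one atom and the extruded carbon stays on C2 as CO2H. C3 (4S in 25) is not touched and becomes 3S; C2 is set by SN2 inversion of the trans-bromide, which should give the 2,3-trans acid (2S), and since C2 passes through a radical in step 16 its configuration is not critical. The step needs ring closure to outrun dehydrobromination to the 4-arylcoumarin: in trans-27 H-4 and Br are cis, so no anti-periplanar hydrogen is available inside the ring, acyl cleavage of the aryl ester by hydroxide is fast, and the phenoxide is held five atoms from the brominated carbon. Regiochemistry is fixed because only the oxygen that was part of the lactone is set free, the second oxygen of ring B (at C4) being a MOM ether.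

Step 15
Reactants: 30 4-bromoresorcinol
Product: 31 1-bromo-2,4-bis(MOMO)benzene
Conditions: NaH (2.4 equiv), MOMCl (2.4 equiv), DMF, 0 → 20 °C
Reagents that add atoms: chloromethyl methyl ether, COCCl
Why: Williamson etherification of both phenoxides.

Step 16
Reactants: 29 acid B; 31 1-bromo-2,4-bis(MOMO)benzene (3 equiv)
Product: 34 nona-MOM gnetumontanin B, via redox-active ester 32 (not isolated), via arylzinc chloride 33 (not isolated)
Conditions: (a) 31, Mg turnings, LiCl, ZnCl2, THF, 20 °C; (b) 29, N-hydroxyphthalimide, iPrN=C=NiPr, DMAP (cat.), CH2Cl2, 20 °C; (c) solutions from (a) and (b), NiCl2·DME (20 mol %), 4,4'-di-tert-butyl-2,2'-bipyridine (40 mol %), THF/DMF, 20 °C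
Reagents that add atoms: none
Why: Nickel-catalysed decarboxylative Negishi coupling as in step 12: the C2 radical of the inner ring is arylated anti to the C3 aryl group, which sets the last stereocentre (2S) and installs the 2,4-dioxygenated ring, and magnesium insertion in the presence of ZnCl2 gives the arylzinc directly.

Step 17
Reactants: 34 nona-MOM gnetumontanin B
Product: 35 gnetumontanin B
Conditions: HCl (1.25 M in MeOH), MeOH/THF, 30 °C, argon, dark
Reagents that add atoms: none
Why: Acid-catalysed transacetalisation of the nine aryl MOM ethers with methanol (dimethoxymethane is lost) under conditions mild enough not to ionise the benzylic C2–O bonds or isomerise the stilbene; no stereocentre is touched.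

**Compound list**

1 | resveratrol, (E)-5-(4-hydroxystyryl)benzene-1,3-diol | Oc1ccc(/C=C/c2cc(O)cc(O)c2)cc1 | starting material
2 | (E)-1,3-bis(MOMO)-5-[4-(MOMO)styryl]benzene | COCOc1ccc(/C=C/c2cc(OCOC)cc(OCOC)c2)cc1 | intermediate
3 | 2,6-bis(MOMO)-4-[(E)-4-(MOMO)styryl]phenyllithium | COCOc1ccc(/C=C/c2cc(OCOC)c([Li])c(OCOC)c2)cc1 | intermediate
4 | 2,6-bis(MOMO)-4-[(E)-4-(MOMO)styryl]benzaldehyde | COCOc1ccc(/C=C/c2cc(OCOC)c(C=O)c(OCOC)c2)cc1 | intermediate
5 | 2-hydroxy-6-(MOMO)-4-[(E)-4-(MOMO)styryl]benzaldehyde | COCOc1ccc(/C=C/c2cc(O)c(C=O)c(OCOC)c2)cc1 | intermediate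
6 | ethyl (E)-3-{2-hydroxy-6-(MOMO)-4-[(E)-4-(MOMO)styryl]phenyl}acrylate | COCOc1ccc(/C=C/c2cc(O)c(/C=C/C(=O)OCC)c(OCOC)c2)cc1 | intermediate
7 | coumarin A, 5-(MOMO)-7-[(E)-4-(MOMO)styryl]-2H-chromen-2-one | COCOc1ccc(/C=C/c2cc(OCOC)c3C=CC(=O)Oc3c2)cc1 | intermediate
8 | 5-bromoresorcinol | Oc1cc(O)cc(Br)c1 | starting material
9 | 1-bromo-3,5-bis(MOMO)benzene | COCOc1cc(Br)cc(OCOC)c1 | intermediate
10 | 3,5-bis(MOMO)phenyllithium | COCOc1cc([Li])cc(OCOC)c1 | intermediate
11 | [3,5-bis(MOMO)phenyl]boronic acid | OB(O)c1cc(OCOC)cc(OCOC)c1 | intermediate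
12 | lactone A, (4S)-4-[3,5-bis(MOMO)phenyl]-5-(MOMO)-7-[(E)-4-(MOMO)styryl]chroman-2-one | COCOc1ccc(/C=C/c2cc(OCOC)c3c(c2)OC(=O)C[C@H]3c2cc(OCOC)cc(OCOC)c2)cc1 | intermediate
13 | lithium enolate of 12 (C2–OLi, C2=C3, 4S) | COCOc1ccc(/C=C/c2cc(OCOC)c3c(c2)OC(O[Li])=C[C@H]3c2cc(OCOC)cc(OCOC)c2)cc1 | intermediate
14 | (3R,4S)-3-bromo-4-[3,5-bis(MOMO)phenyl]-5-(MOMO)-7-[(E)-4-(MOMO)styryl]chroman-2-one (trans) | COCOc1ccc(/C=C/c2cc(OCOC)c3c(c2)OC(=O)[C@H](Br)[C@H]3c2cc(OCOC)cc(OCOC)c2)cc1 | intermediate
15 | (2R,3S)-2-bromo-3-[3,5-bis(MOMO)phenyl]-3-{2-hydroxy-6-(MOMO)-4-[(E)-4-(MOMO)styryl]phenyl}propanoic acid (present as its disodium salt) | COCOc1ccc(/C=C/c2cc(OCOC)c(c(O)c2)[C@@H]([C@@H](Br)C(=O)O)c2cc(OCOC)cc(OCOC)c2)cc1 | intermediate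
16 | acid A, (2S,3S)-3-[3,5-bis(MOMO)phenyl]-4-(MOMO)-6-[(E)-4-(MOMO)styryl]-2,3-dihydrobenzofuran-2-carboxylic acid | COCOc1ccc(/C=C/c2cc(OCOC)c3c(c2)O[C@H](C(=O)O)[C@H]3c2cc(OCOC)cc(OCOC)c2)cc1 | intermediate
17 | 2,6-dihydroxybenzaldehyde | O=Cc1c(O)cccc1O | starting material
18 | ethyl (E)-3-(2,6-dihydroxyphenyl)acrylate | CCOC(=O)/C=C/c1c(O)cccc1O | intermediate
19 | 5-hydroxy-2H-chromen-2-one | O=C1C=Cc2c(O)cccc2O1 | intermediate
20 | 5-hydroxy-8-iodo-2H-chromen-2-one | O=C1C=Cc2c(O)ccc(I)c2O1 | intermediate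
21 | 8-iodo-5-(MOMO)-2H-chromen-2-one | COCOc1ccc(I)c2OC(=O)C=Cc12 | intermediate
22 | 1,3-dioxoisoindolin-2-yl ester of 16 | COCOc1ccc(/C=C/c2cc(OCOC)c3c(c2)O[C@H](C(=O)ON2C(=O)c4ccccc4C2=O)[C@H]3c2cc(OCOC)cc(OCOC)c2)cc1 | intermediate
23 | [5-(MOMO)-2-oxo-2H-chromen-8-yl]zinc iodide | COCOc1ccc([Zn]I)c2OC(=O)C=Cc12 | intermediate
24 | 8-{(2S,3S)-3-[3,5-bis(MOMO)phenyl]-4-(MOMO)-6-[(E)-4-(MOMO)styryl]-2,3-dihydrobenzofuran-2-yl}-5-(MOMO)-2H-chromen-2-one | COCOc1ccc(/C=C/c2cc(OCOC)c3c(c2)O[C@H](c2ccc(OCOC)c4C=CC(=O)Oc24)[C@H]3c2cc(OCOC)cc(OCOC)c2)cc1 | intermediate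
25 | lactone B, (4S)-4-[3,5-bis(MOMO)phenyl]-8-{(2S,3S)-dihydrobenzofuran-2-yl unit of 24}-5-(MOMO)chroman-2-one | COCOc1ccc(/C=C/c2cc(OCOC)c3c(c2)O[C@H](c2ccc(OCOC)c4c2OC(=O)C[C@H]4c2cc(OCOC)cc(OCOC)c2)[C@H]3c2cc(OCOC)cc(OCOC)c2)cc1 | intermediate
26 | lithium enolate of 25 (C2–OLi, C2=C3, 4S) | COCOc1ccc(/C=C/c2cc(OCOC)c3c(c2)O[C@H](c2ccc(OCOC)c4c2OC(O[Li])=C[C@H]4c2cc(OCOC)cc(OCOC)c2)[C@H]3c2cc(OCOC)cc(OCOC)c2)cc1 | intermediate
27 | (3R,4S)-3-bromo derivative of 25 (trans) | COCOc1ccc(/C=C/c2cc(OCOC)c3c(c2)O[C@H](c2ccc(OCOC)c4c2OC(=O)[C@H](Br)[C@H]4c2cc(OCOC)cc(OCOC)c2)[C@H]3c2cc(OCOC)cc(OCOC)c2)cc1 | intermediate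
28 | (2R,3S)-2-bromo-3-[3,5-bis(MOMO)phenyl]-3-{2-hydroxy-6-(MOMO)-3-[(2S,3S)-dihydrobenzofuran-2-yl unit of 24]phenyl}propanoic acid (present as its disodium salt) | COCOc1ccc(/C=C/c2cc(OCOC)c3c(c2)O[C@H](c2ccc(OCOC)c(c2O)[C@@H]([C@@H](Br)C(=O)O)c2cc(OCOC)cc(OCOC)c2)[C@H]3c2cc(OCOC)cc(OCOC)c2)cc1 | intermediate
29 | acid B, (2S,3S)-3-[3,5-bis(MOMO)phenyl]-7-{(2S,3S)-3-[3,5-bis(MOMO)phenyl]-4-(MOMO)-6-[(E)-4-(MOMO)styryl]-2,3-dihydrobenzofuran-2-yl}-4-(MOMO)-2,3-dihydrobenzofuran-2-carboxylic acid | COCOc1ccc(/C=C/c2cc(OCOC)c3c(c2)O[C@H](c2ccc(OCOC)c4c2O[C@H](C(=O)O)[C@H]4c2cc(OCOC)cc(OCOC)c2)[C@H]3c2cc(OCOC)cc(OCOC)c2)cc1 | intermediate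
30 | 4-bromoresorcinol | Oc1ccc(Br)c(O)c1 | starting material
31 | 1-bromo-2,4-bis(MOMO)benzene | COCOc1ccc(Br)c(OCOC)c1 | intermediate
32 | 1,3-dioxoisoindolin-2-yl ester of 29 | COCOc1ccc(/C=C/c2cc(OCOC)c3c(c2)O[C@H](c2ccc(OCOC)c4c2O[C@H](C(=O)ON2C(=O)c5ccccc5C2=O)[C@H]4c2cc(OCOC)cc(OCOC)c2)[C@H]3c2cc(OCOC)cc(OCOC)c2)cc1 | intermediate
33 | [2,4-bis(MOMO)phenyl]zinc chloride | COCOc1ccc([Zn]Cl)c(OCOC)c1 | intermediate
34 | nona-MOM ether of gnetumontanin B (2S,3S in both rings) | COCOc1ccc(/C=C/c2cc(OCOC)c3c(c2)O[C@H](c2ccc(OCOC)c4c2O[C@H](c2ccc(OCOC)cc2OCOC)[C@H]4c2cc(OCOC)cc(OCOC)c2)[C@H]3c2cc(OCOC)cc(OCOC)c2)cc1 | intermediate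
35 | gnetumontanin B | Oc1ccc(/C=C/c2cc(O)c3c(c2)O[C@H](c2ccc(O)c4c2O[C@H](c2ccc(O)cc2O)[C@H]4c2cc(O)cc(O)c2)[C@H]3c2cc(O)cc(O)c2)cc1 | target

**Step count and risks**

Total steps: 17. Longest linear sequence: 11 steps (1 → 2 → 4 → 5 → 7 → 12 → 16 → 24 → 25 → 29 → 34 → 35; steps 1, 2, 3, 4, 7, 8, 12, 13, 14, 16, 17).

Steps most likely to fail:

Step 13 (and, in the same way, step 7). The 5-alkoxycoumarin is electron-rich and hindered at C4 by the peri MOM ether, so insertion into the aryl–rhodium bond may be slow; protodeboronation of the boronic acid and hydrolytic opening of the lactone could then outrun the addition, or facial selectivity could erode. The fallback sets out from 24 and comes back at 25. It separates C–C bond formation from the stereo-determining event. 24 would be arylated at C4 of the coumarin with 11 under oxidative Heck conditions (Pd(OAc)2, 1,10-phenanthroline, O2, DMF, 80 °C) to give the 4-aryl coumarin F1. Copper hydride conjugate reduction (Cu(OAc)2·H2O, the enantiomer of DTBM-SEGPHOS that leads to the 4S lactone, diethoxymethylsilane, t-BuOH, toluene, 0 °C) would then set the same centre by hydride delivery and give 25.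

Step 12 (and step 16). Capture of the hindered secondary α-alkoxy radical by the aryl–nickel species may be slow, so that reduction or dimerisation of the radical and homocoupling of the arylzinc take over. The fallback sets out from 16 and 21 and comes back at 24. The redox-active ester 22 would be isolated and joined to aryl iodide 21 by reductive cross-electrophile coupling (NiBr2·DME, 4,4'-di-tert-butyl-2,2'-bipyridine, Zn powder, N,N-dimethylacetamide, 20 °C). This avoids the preformed organozinc and reverses the order of events at nickel (oxidative addition of the aryl iodide first, radical capture second); it makes no new compound (F0).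

Step 14 (and step 8). After bromination, dehydrobromination to the 4-arylcoumarin or direct hydrolysis of the C–Br bond may compete with the ring closure once the lactone has opened. The fallback sets out from 25 and comes back at 29; it carries out the same contraction stepwise without a halide. The enolate of 25 (LiN(SiMe3)2, THF, −78 °C) would be hydroxylated with 2-(phenylsulfonyl)-3-phenyloxaziridine anti to the C4 aryl group to give the trans-3-hydroxy lactone F2. NaOMe in MeOH at 0 °C would open it to the phenol methyl 2-hydroxy ester F3. Mitsunobu etherification (PPh3, diisopropyl azodicarboxylate, THF, 0 °C) would close the five-membered ring with inversion at the carbinol carbon to the trans methyl ester F4, and LiOH in THF/H2O would give 29.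

Further compounds

F1 | step 13 | 4-[3,5-bis(MOMO)phenyl]-8-{(2S,3S)-dihydrobenzofuran-2-yl unit of 24}-5-(MOMO)-2H-chromen-2-one | COCOc1ccc(/C=C/c2cc(OCOC)c3c(c2)O[C@H](c2ccc(OCOC)c4c2OC(=O)C=C4c2cc(OCOC)cc(OCOC)c2)[C@H]3c2cc(OCOC)cc(OCOC)c2)cc1
F0 | step 12 | none | none
F2 | step 14 | (3R,4S)-3-hydroxy derivative of 25 (trans) | COCOc1ccc(/C=C/c2cc(OCOC)c3c(c2)O[C@H](c2ccc(OCOC)c4c2OC(=O)[C@H](O)[C@H]4c2cc(OCOC)cc(OCOC)c2)[C@H]3c2cc(OCOC)cc(OCOC)c2)cc1
F3 | step 14 | methyl (2R,3S)-2-hydroxy-3-[3,5-bis(MOMO)phenyl]-3-{2-hydroxy-6-(MOMO)-3-[(2S,3S)-dihydrobenzofuran-2-yl unit of 24]phenyl}propanoate | COCOc1ccc(/C=C/c2cc(OCOC)c3c(c2)O[C@H](c2ccc(OCOC)c(c2O)[C@@H]([C@@H](O)C(=O)OC)c2cc(OCOC)cc(OCOC)c2)[C@H]3c2cc(OCOC)cc(OCOC)c2)cc1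
F4 | step 14 | methyl ester of 29 (2S,3S in both rings) | COCOc1ccc(/C=C/c2cc(OCOC)c3c(c2)O[C@H](c2ccc(OCOC)c4c2O[C@H](C(=O)OC)[C@H]4c2cc(OCOC)cc(OCOC)c2)[C@H]3c2cc(OCOC)cc(OCOC)c2)cc1
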